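**Plan**

- Retrosynthesis: the phenol is unmasked last from a benzyl ether and the C1 ketone is traced to a C1 carbinol; a formyl group is put back on C2; ring B is then cut at C1–C2 and C3–C4; finally the aryl–CH2 bond between ring A and the 3,4-dimethoxyphenyl unit is cut.
- Enabling feature (tetralone numbering: C1 carbonyl, C2 and C3 methyl-bearing, C4 aryl-bearing, C4a/C8a the fusion carbons of phenol ring A): ring B is a six-membered ring fused to aromatic ring A, so C1–C8a–C4a–C4 is a masked hydroxy-ortho-quinodimethane, and C2–C3 with its two cis methyls is a 2-butene unit that becomes (E)-2-methylbut-2-enal once a removable formyl group sits on C2.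
- Forward order: isovanillin is benzylated, brominated and joined to the 3,4-dimethoxybenzyl unit by Negishi coupling; photoenolisation/Diels–Alder with tiglaldehyde closes ring B, the only ring made; silylation, rhodium decarbonylation, desilylation, oxidation at C1 and hydrogenolysis finish the target.
- Stereochemistry: the cis-2,3-dimethyl relation comes from the (E)-geometry of the dienophile; the trans C3/C4 relation from the formyl-endo transition state with the aryl group outward on the dienol; the absolute sense from the TADDOLate ligand on titanium; C2–H from stereoretentive decarbonylation; the C1 carbinol centre is sacrificial.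

Key step: step 4

Assumption: (R,R)-TADDOL is written as the ligand enantiomer that opens the required dienol face; should a pilot run show the opposite sense, (S,S)-TADDOL is used with nothing else changed.

**Route**

Step 1
Reactants: 1 isovanillin (3-hydroxy-4-methoxybenzaldehyde)
Product: 2 3-(benzyloxy)-4-methoxybenzaldehyde
Conditions: BnBr, K2CO3, DMF, 25 °C
Reagents that add atoms: benzyl bromide, BrCc1ccccc1
Why: Williamson ether synthesis, in which the phenoxide formed by K2CO3 displaces bromide from benzyl bromide (SN2) and the phenol is masked as an ether that should withstand every step up to the final hydrogenolysis.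

Step 2
Reactants: 2 3-(benzyloxy)-4-methoxybenzaldehyde
Product: 3 5-(benzyloxy)-2-bromo-4-methoxybenzaldehyde
Conditions: Br2, NaOAc, AcOH, 25 °C
Reagents that add atoms: bromine, BrBr
Why: Electrophilic aromatic bromination should occur para to the benzyloxy group, because the 4-methoxy group is deactivated by conjugation with the para formyl group (as in the bromination of veratraldehyde), while NaOAc takes up HBr and spares the benzyl ether.

Step 3
Reactants: 3 5-(benzyloxy)-2-bromo-4-methoxybenzaldehyde; 4 3,4-dimethoxybenzyl chloride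
Product: 6 5-(benzyloxy)-2-(3,4-dimethoxybenzyl)-4-methoxybenzaldehyde, via (3,4-dimethoxybenzyl)zinc chloride 5 (not isolated)
Conditions: 4, Zn dust, LiCl, THF, 25 °C; then slow addition to 3, Pd(OAc)2 (2 mol %), SPhos (4 mol %), THF, 25 °C
Reagents that add atoms: none
Why: Negishi cross-coupling, in which LiCl-assisted zinc insertion into the benzylic C–Cl bond gives 5 and zerovalent palladium formed in situ inserts into the formyl-activated C–Br bond, transmetalates and reductively eliminates to the diarylmethane, the fast room-temperature coupling and slow addition of 5 keeping 1,2-addition to the electron-rich aldehyde in check.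

Step 4
Reactants: 6 5-(benzyloxy)-2-(3,4-dimethoxybenzyl)-4-methoxybenzaldehyde; 7 (E)-2-methylbut-2-enal (tiglaldehyde)
Product: 9 (1S,2R,3S,4R)-7-(benzyloxy)-4-(3,4-dimethoxyphenyl)-1-hydroxy-6-methoxy-2,3-dimethyl-1,2,3,4-tetrahydronaphthalene-2-carbaldehyde, via (E,E)-hydroxy-ortho-quinodimethane 8 (not isolated)
Conditions: Ti(Oi-Pr)4 (1.5 equiv), (R,R)-TADDOL (1.6 equiv), 4 Å MS, toluene, 25 °C; then 6, 7 (5 equiv), degassed, hν (365 nm), 0–25 °C; hydrolytic work-up
Reagents that add atoms: none
Why: Photoexcitation of the aryl aldehyde is followed by a 1,5-hydrogen shift from the doubly benzylic CH2 to the carbonyl oxygen, giving the (E,E)-hydroxy-ortho-quinodimethane 8 (hydroxyl and aryl outward), whose oxygen is taken up by the tetravalent titanium TADDOLate while the carbonyl oxygen of 7 coordinates to the same metal centre. The closest known reaction type is the Ti(Oi-Pr)4/TADDOL-mediated enantioselective photoenolisation/Diels–Alder reaction of 2-alkylbenzaldehydes with α,β-unsaturated carbonyl compounds, combined with the long-known photoenol cycloadditions of 2-benzylbenzaldehydes that lead to aryltetralins. Ring B is closed by an intermolecular, concerted suprafacial [4+2] cycloaddition in which C1–C2 and C3–C4 form together and ring A regains aromaticity. C1 and C4 follow from the outward positions of hydroxyl and aryl on the dienol (cis to each other), C2 from the formyl-endo approach held by the O–Ti–O=C bridge (formyl cis to C1–OH, methyl trans), and C3 from the (E)-geometry of 7, which keeps both methyls cis to each other, exo, and therefore trans to the C4 aryl group. The absolute configuration of all four centres is set by the twofold-symmetric TADDOLate, which leaves one face of the bound dienol open to the enal. The step needs regio-, endo- and facial selectivity: the first two are secured by the donor hydroxyl at C1 (largest diene coefficient at C4, which pairs with the β-carbon of the enal) and by two-point binding to titanium, the third by the ligand, and irradiation at 365 nm, where only the aryl aldehyde absorbs appreciably, protects the geometry of 7.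

Step 5
Reactants: 9 (1S,2R,3S,4R)-7-(benzyloxy)-4-(3,4-dimethoxyphenyl)-1-hydroxy-6-methoxy-2,3-dimethyl-1,2,3,4-tetrahydronaphthalene-2-carbaldehyde
Product: 10 (1S,2R,3S,4R)-7-(benzyloxy)-4-(3,4-dimethoxyphenyl)-6-methoxy-2,3-dimethyl-1-[(triethylsilyl)oxy]-1,2,3,4-tetrahydronaphthalene-2-carbaldehyde
Conditions: TESOTf, 2,6-lutidine, CH2Cl2, −78 → 0 °C
Reagents that add atoms: triethylsilyl trifluoromethanesulfonate, CC[Si](CC)(CC)OS(=O)(=O)C(F)(F)F
Why: Silylation of a hindered secondary alcohol with a silyl triflate and a non-nucleophilic base should proceed without retro-aldol cleavage of the β-hydroxy aldehyde, and the formyl group, lacking an α-hydrogen, cannot form an enol silyl ether.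

Step 6
Reactants: 10 (1S,2R,3S,4R)-7-(benzyloxy)-4-(3,4-dimethoxyphenyl)-6-methoxy-2,3-dimethyl-1-[(triethylsilyl)oxy]-1,2,3,4-tetrahydronaphthalene-2-carbaldehyde
Product: 11 {[(1R,2S,3S,4R)-7-(benzyloxy)-4-(3,4-dimethoxyphenyl)-6-methoxy-2,3-dimethyl-1,2,3,4-tetrahydronaphthalen-1-yl]oxy}triethylsilane
Conditions: RhCl(PPh3)3 (1.2 equiv), PhCN, 130 °C
Reagents that add atoms: none
Why: Tsuji–Wilkinson decarbonylation, in which the formyl C–H bond adds oxidatively to monovalent rhodium, the alkyl group migrates from the acyl carbon to trivalent rhodium and C–H reductive elimination follows, each event with retention, so that hydrogen takes the place of the formyl group at C2 and the cis-2,3-dimethyl relation is kept (the C1 and C2 descriptors change only through priority rules).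

Step 7
Reactants: 11 {[(1R,2S,3S,4R)-7-(benzyloxy)-4-(3,4-dimethoxyphenyl)-6-methoxy-2,3-dimethyl-1,2,3,4-tetrahydronaphthalen-1-yl]oxy}triethylsilane
Product: 12 (1R,2S,3S,4R)-7-(benzyloxy)-4-(3,4-dimethoxyphenyl)-6-methoxy-2,3-dimethyl-1,2,3,4-tetrahydronaphthalen-1-ol
Conditions: TBAF, THF, 0 → 25 °C
Reagents that add atoms: none
Why: Fluoride-mediated desilylation driven by the strong Si–F bond should free the C1 carbinol, while the benzyl and methyl ethers are inert to fluoride.

Step 8
Reactants: 12 (1R,2S,3S,4R)-7-(benzyloxy)-4-(3,4-dimethoxyphenyl)-6-methoxy-2,3-dimethyl-1,2,3,4-tetrahydronaphthalen-1-ol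
Product: 13 (2S,3S,4R)-7-(benzyloxy)-4-(3,4-dimethoxyphenyl)-6-methoxy-2,3-dimethyl-3,4-dihydronaphthalen-1(2H)-one
Conditions: Dess–Martin periodinane, NaHCO3, CH2Cl2, 0 → 25 °C
Reagents that add atoms: none
Why: Dess–Martin oxidation of the benzylic secondary alcohol to the aryl ketone under buffered, non-basic conditions should leave the now epimerisable C2 centre, α to the new carbonyl, untouched.

Step 9
Reactants: 13 (2S,3S,4R)-7-(benzyloxy)-4-(3,4-dimethoxyphenyl)-6-methoxy-2,3-dimethyl-3,4-dihydronaphthalen-1(2H)-one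
Product: 14 schisandrone, (2S,3S,4R)-4-(3,4-dimethoxyphenyl)-7-hydroxy-6-methoxy-2,3-dimethyl-3,4-dihydronaphthalen-1(2H)-one
Conditions: H2 (1 atm), Pd/C (10% palladium on carbon), EtOAc, 25 °C, stopped at full conversion
Reagents that add atoms: none
Why: Catalytic hydrogenolysis of the benzyl aryl ether under neutral conditions should release the phenol much faster than the para-methoxy-deactivated aryl ketone is reduced, and it does not enolise C2.

**Compound list**

1 | isovanillin (3-hydroxy-4-methoxybenzaldehyde) | O=Cc1ccc(OC)c(O)c1 | starting material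
2 | 3-(benzyloxy)-4-methoxybenzaldehyde | O=Cc1ccc(OC)c(OCc2ccccc2)c1 | intermediate
3 | 5-(benzyloxy)-2-bromo-4-methoxybenzaldehyde | O=Cc1cc(OCc2ccccc2)c(OC)cc1Br | intermediate
4 | 3,4-dimethoxybenzyl chloride | ClCc1ccc(OC)c(OC)c1 | starting material
5 | (3,4-dimethoxybenzyl)zinc chloride | Cl[Zn]Cc1ccc(OC)c(OC)c1 | intermediate (not isolated)
6 | 5-(benzyloxy)-2-(3,4-dimethoxybenzyl)-4-methoxybenzaldehyde | O=Cc1cc(OCc2ccccc2)c(OC)cc1Cc1ccc(OC)c(OC)c1 | intermediate
7 | (E)-2-methylbut-2-enal (tiglaldehyde) | C/C=C(\C)C=O | starting material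
8 | (E,E)-hydroxy-ortho-quinodimethane (photoenol of 6; hydroxyl and aryl outward) | O/C=C1\C=C(OCc2ccccc2)C(OC)=C/C1=C\c1ccc(OC)c(OC)c1 | intermediate (not isolated)
9 | (1S,2R,3S,4R)-7-(benzyloxy)-4-(3,4-dimethoxyphenyl)-1-hydroxy-6-methoxy-2,3-dimethyl-1,2,3,4-tetrahydronaphthalene-2-carbaldehyde | COc1cc2c(cc1OCc1ccccc1)[C@H](O)[C@](C)(C=O)[C@@H](C)[C@@H]2c1ccc(OC)c(OC)c1 | intermediate
10 | (1S,2R,3S,4R)-7-(benzyloxy)-4-(3,4-dimethoxyphenyl)-6-methoxy-2,3-dimethyl-1-[(triethylsilyl)oxy]-1,2,3,4-tetrahydronaphthalene-2-carbaldehyde | COc1cc2c(cc1OCc1ccccc1)[C@H](O[Si](CC)(CC)CC)[C@](C)(C=O)[C@@H](C)[C@@H]2c1ccc(OC)c(OC)c1 | intermediate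
11 | {[(1R,2S,3S,4R)-7-(benzyloxy)-4-(3,4-dimethoxyphenyl)-6-methoxy-2,3-dimethyl-1,2,3,4-tetrahydronaphthalen-1-yl]oxy}triethylsilane | COc1cc2c(cc1OCc1ccccc1)[C@H](O[Si](CC)(CC)CC)[C@@H](C)[C@@H](C)[C@@H]2c1ccc(OC)c(OC)c1 | intermediate
12 | (1R,2S,3S,4R)-7-(benzyloxy)-4-(3,4-dimethoxyphenyl)-6-methoxy-2,3-dimethyl-1,2,3,4-tetrahydronaphthalen-1-ol | COc1cc2c(cc1OCc1ccccc1)[C@H](O)[C@@H](C)[C@@H](C)[C@@H]2c1ccc(OC)c(OC)c1 | intermediate
13 | (2S,3S,4R)-7-(benzyloxy)-4-(3,4-dimethoxyphenyl)-6-methoxy-2,3-dimethyl-3,4-dihydronaphthalen-1(2H)-one | COc1cc2c(cc1OCc1ccccc1)C(=O)[C@@H](C)[C@@H](C)[C@@H]2c1ccc(OC)c(OC)c1 | intermediate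
14 | schisandrone, (2S,3S,4R)-4-(3,4-dimethoxyphenyl)-7-hydroxy-6-methoxy-2,3-dimethyl-3,4-dihydronaphthalen-1(2H)-one | COc1cc2c(cc1O)C(=O)[C@@H](C)[C@@H](C)[C@@H]2c1ccc(OC)c(OC)c1 | target

**Step count**

Total: 9 steps. Longest linear sequence: 9 steps (1 → 14); 4 and 7 are commercial and enter in steps 3 and 4.

**Steps most likely to fail**

Step 4. The chiral titanium complex may discriminate the two dienol faces incompletely when the dienophile is an acyclic, trisubstituted enal, and the bulky complex may slow the cycloaddition. The fallback replaces ligand control by resolution. Setting out from 6 and 7, irradiation at 365 nm with Ti(Oi-Pr)4 alone should give the racemic endo cycloadduct F1. Steglich esterification of its C1 hydroxyl with (S)-O-methylmandelic acid (DCC, DMAP, CH2Cl2) should give the (1S,2R,3S,4R)-configured O-methylmandelate F2 and the diastereomeric (1R,2S,3R,4S)-configured O-methylmandelate F3, to be separated by chromatography or crystallisation. F2 carries the ester in place of the silyl ether through the RhCl(PPh3)3 decarbonylation to the decarbonylated O-methylmandelate F4, and methanolysis (K2CO3, MeOH) brings the route back at alcohol 12.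

Step 6. Oxidative addition at the neopentyl-type formyl group may be slow, and β-hydride elimination from the tertiary alkylrhodium hydride may overtake C–H reductive elimination and lead to olefins. The fallback removes the formyl group by retro-Claisen cleavage instead of metal decarbonylation. Setting out from 9, Dess–Martin oxidation (NaHCO3, CH2Cl2) of the C1 carbinol should give the β-keto aldehyde F5. NaOMe in THF at −78 °C should add to the formyl group and expel the C1–C2 enolate with loss of methyl formate. Quenching at −78 °C with AcOH should protonate C2 on the face anti to the C3 methyl, giving the cis-2,3 ketone and rejoining the route at 13, so that steps 5 to 7 are not needed. In this variant C2 rests on kinetic protonation and not on retention, so the C2 epimer has to be looked for and removed.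

Step 3. The benzylic zinc reagent may add to the unprotected formyl group, and Wurtz-type homocoupling may compete during zinc insertion into the electron-rich benzyl chloride. The fallback reverses the polarity of the coupling. Setting out from 3, Miyaura borylation (B2pin2, Pd(dppf)Cl2, KOAc, dioxane, 80 °C) should give the aryl pinacol boronate F6, which is joined to chloride 4 by Suzuki–Miyaura coupling (Pd(PPh3)4, K2CO3, toluene/EtOH/H2O, 80 °C) to return at 6.

**Further compounds**

F1 | step 4 | racemic (1S,2R,3S,4R)/(1R,2S,3R,4S)-7-(benzyloxy)-4-(3,4-dimethoxyphenyl)-1-hydroxy-6-methoxy-2,3-dimethyl-1,2,3,4-tetrahydronaphthalene-2-carbaldehyde | COc1cc2c(cc1OCc1ccccc1)[C@H](O)[C@](C)(C=O)[C@@H](C)[C@@H]2c1ccc(OC)c(OC)c1.COc1cc2c(cc1OCc1ccccc1)[C@@H](O)[C@@](C)(C=O)[C@H](C)[C@H]2c1ccc(OC)c(OC)c1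
F2 | step 4 | (1S,2R,3S,4R)-7-(benzyloxy)-4-(3,4-dimethoxyphenyl)-2-formyl-6-methoxy-2,3-dimethyl-1,2,3,4-tetrahydronaphthalen-1-yl (S)-2-methoxy-2-phenylacetate | COc1cc2c(cc1OCc1ccccc1)[C@H](OC(=O)[C@@H](OC)c1ccccc1)[C@](C)(C=O)[C@@H](C)[C@@H]2c1ccc(OC)c(OC)c1
F3 | step 4 | (1R,2S,3R,4S)-7-(benzyloxy)-4-(3,4-dimethoxyphenyl)-2-formyl-6-methoxy-2,3-dimethyl-1,2,3,4-tetrahydronaphthalen-1-yl (S)-2-methoxy-2-phenylacetate | COc1cc2c(cc1OCc1ccccc1)[C@@H](OC(=O)[C@@H](OC)c1ccccc1)[C@@](C)(C=O)[C@H](C)[C@H]2c1ccc(OC)c(OC)c1
F4 | step 4 | (1R,2S,3S,4R)-7-(benzyloxy)-4-(3,4-dimethoxyphenyl)-6-methoxy-2,3-dimethyl-1,2,3,4-tetrahydronaphthalen-1-yl (S)-2-methoxy-2-phenylacetate | COc1cc2c(cc1OCc1ccccc1)[C@H](OC(=O)[C@@H](OC)c1ccccc1)[C@@H](C)[C@@H](C)[C@@H]2c1ccc(OC)c(OC)c1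
F5 | step 6 | (2S,3S,4R)-7-(benzyloxy)-4-(3,4-dimethoxyphenyl)-6-methoxy-2,3-dimethyl-1-oxo-1,2,3,4-tetrahydronaphthalene-2-carbaldehyde | COc1cc2c(cc1OCc1ccccc1)C(=O)[C@](C)(C=O)[C@@H](C)[C@@H]2c1ccc(OC)c(OC)c1
F6 | step 3 | 5-(benzyloxy)-4-methoxy-2-(4,4,5,5-tetramethyl-1,3,2-dioxaborolan-2-yl)benzaldehyde | O=Cc1cc(OCc2ccccc2)c(OC)cc1B1OC(C)(C)C(C)(C)O1
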